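**Plan**
1. Retrosynthesis: remove the acetyl group, then cut C12–C13 (B-alkyl Suzuki) and C11=C12 (Wittig). Write in three helpers: a 1α-oxygen, C5=C6, and C8=C9 with C11 as a lactone carbonyl. Then cut C7–C8 and C9–C10 of ring B together by a retro-[4+2], and last the ester bond C11–O.
2. Enabling feature: ring B (C5–C10) is a cyclohexane hinged on quaternary C10. C10 carries ring-A carbon C1 and, through C9, side-chain carbon C11 in a 1,3-relation. A C1–O–C11(=O) bridge can therefore hold the unit C17–C8≡C9–C11 (a but-2-ynoate) over the ring-A diene C10=C5–C6=C7.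
3. Forward order: ring A comes from a bought cyclohexenone. Ring B and a temporary γ-lactone arise in one intramolecular Diels–Alder step. The C13–C16 end of the chain is joined last.
4. Stereochemistry: C1 is set by CBS catalysis and relays to C10 in the cycloaddition. The β-methyl on C10 then steers hydrogen (C5), peracid oxygen (C8) and a proton (C9) to the α face. 13E comes from syn-hydrozirconation and a stereoretentive coupling.
5. Removal of the helpers: C5=C6 by hydrogenation, the lactone by LiAlH4, C8=C9 by epoxidation/SmI2, and 1α-OH by Barton–McCombie deoxygenation.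

Key step: step 5

Remark: labdane atom numbers (C1–C20; C17 = methyl on C8, C20 = methyl on C10) are used for all compounds, and α means the face opposite to C20. Compounds 1, 7 and 18 are taken as catalogue chemicals.

**Step 1**
Reactants: 1 3-ethoxy-2-methylcyclohex-2-en-1-one
Product: 3 3-ethoxy-2,6,6-trimethylcyclohex-2-en-1-one, via 6-methyl enone 2 (not isolated)
Conditions: LDA, THF, −78 °C, then MeI; second LDA, −78 °C, then MeI, → rt (one flask)
Reagents that add atoms: iodomethane, CI
Why: Kinetic α′-deprotonation of the vinylogous ester (Stork–Danheiser enolate alkylation) occurs only at C6 of the ring, so two LDA/MeI cycles should build the gem-dimethyl carbon (C4 of the target).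

**Step 2**
Reactants: 3 3-ethoxy-2,6,6-trimethylcyclohex-2-en-1-one
Product: 5 2,4,4-trimethyl-3-vinylcyclohex-2-en-1-one, via tertiary vinyl carbinol 4 (not isolated)
Conditions: CH2=CHMgBr, THF, 0 °C → rt; then 1 M HCl, rt
Reagents that add atoms: vinylmagnesium bromide, C=C[Mg]Br; water, O
Why: In this Stork–Danheiser 1,2-addition/carbonyl transposition the carbonyl has no α-hydrogen on its hindered side, so addition should win, and aqueous acid then ionises the tertiary allylic alcohol and hydrolyses the enol ether to the transposed dienone.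

**Step 3**
Reactants: 5 2,4,4-trimethyl-3-vinylcyclohex-2-en-1-one
Product: 6 (S)-2,4,4-trimethyl-3-vinylcyclohex-2-en-1-ol (1α-OH)
Conditions: (R)-Me-CBS (cat.), catecholborane, PhMe, −78 °C
Reagents that add atoms: none
Why: In this Corey–Bakshi–Shibata reduction the fully substituted alkenyl arm acts as the large group and the CH2 arm as the small one, so the (R)-catalyst should deliver hydride to the face that gives the (S)-carbinol, and catecholborane at low temperature should reduce 1,2 without hydroborating the vinyl group.

**Step 4**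
Reactants: 6 (S)-2,4,4-trimethyl-3-vinylcyclohex-2-en-1-ol; 7 but-2-ynoic acid
Product: 8 (S)-2,4,4-trimethyl-3-vinylcyclohex-2-en-1-yl but-2-ynoate
Conditions: DCC, DMAP (cat.), CH2Cl2, 0 °C
Reagents that add atoms: none
Why: Steglich esterification is neutral, as the ionisation-prone dienylic alcohol requires, and acylates oxygen only, so C1 keeps its configuration.

**Step 5**
Reactants: 8 (S)-2,4,4-trimethyl-3-vinylcyclohex-2-en-1-yl but-2-ynoate
Product: 9 drima-5,8-dien-11,1α-olide (1α-O; 10β-CH3)
Conditions: PhMe (0.01 M), BHT, solid Na2CO3, 140 °C, sealed tube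
Reagents that add atoms: none
Why: Heating brings the s-cis diene C10=C5–C6=C7 and the tethered ynoate C8≡C9 into a concerted, asynchronous, suprafacial [4π+2π] cycloaddition in which C7–C8 and C9–C10 form together. The closest known reaction type is the thermal ester-tethered type-1 intramolecular Diels–Alder reaction of 3-vinylcyclohex-2-enyl alkynoates. Ring B closes as the six-membered cycloaddition ring, and the temporary γ-lactone (C1–O–C11–C9–C10) closes as a five-membered ring in the fused mode that a three-atom tether allows. The only new stereocentre, quaternary C10, is controlled by the C1 carbinol, because the short tether lets the alkyne reach only the diene face on which the C1–O bond stands, so C9 bonds cis to O1 (α) and methyl C20 is pushed to the β face. Regiochemistry (C9 to C10, C8 to C7) is fixed by the tether and matches the polarity (nucleophilic terminus C7 to the β-carbon C8), and an alkyne dienophile removes any endo/exo question. The step needs the cycloaddition to outrun the 1,5-hydrogen shift of the Z-methyl diene and ionisation or elimination of the dienylic ester, which high dilution, acid-free conditions and BHT should secure.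

**Step 6**
Reactants: 9 drima-5,8-dien-11,1α-olide
Product: 10 5α-drim-8-en-11,1α-olide
Conditions: H2 (4 atm), 10% Pd/C, EtOAc, rt
Reagents that add atoms: none
Why: In this heterogeneous catalytic hydrogenation the isolated trisubstituted C5=C6 should be reduced while the tetrasubstituted, lactone-conjugated C8=C9 stays, and hydrogen should arrive on the α face because the axial C20 methyl and the 4β-methyl cover the β face, which sets 5α-H (trans-decalin).

**Step 7**
Reactants: 10 5α-drim-8-en-11,1α-olide
Product: 11 drim-8-ene-1α,11-diol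
Conditions: LiAlH4, Et2O, 0 °C → rt
Reagents that add atoms: none
Why: Hydride 1,2-reduction of the hindered α,β-unsaturated lactone opens the temporary ring to the allylic primary alcohol (C11) and the free 1α-OH without touching a stereocentre.

**Step 8**
Reactants: 11 drim-8-ene-1α,11-diol
Product: 12 8α,9α-epoxydrimane-1α,11-diol
Conditions: mCPBA, NaHCO3, CH2Cl2, 0 °C
Reagents that add atoms: 3-chloroperoxybenzoic acid, OOC(=O)c1cccc(Cl)c1
Why: In this Prilezhaev epoxidation of the only, electron-rich tetrasubstituted alkene the axial C20 methyl blocks the β face and the 1α-OH can hydrogen-bond the peracid on the α face, so the α-epoxide should form and fix the C8–O configuration.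

**Step 9**
Reactants: 12 8α,9α-epoxydrimane-1α,11-diol
Product: 13 8α,9α-epoxy-1α-hydroxydriman-11-al
Conditions: TEMPO (cat.), PhI(OAc)2, NaHCO3, CH2Cl2, rt
Reagents that add atoms: none
Why: Oxoammonium (TEMPO) oxidation takes the primary alcohol in preference to the hindered axial 1α-OH and stops at the aldehyde in the absence of water.

**Step 10**
Reactants: 13 8α,9α-epoxy-1α-hydroxydriman-11-al
Product: 14 1α,8α-dihydroxydriman-11-al (9α-H)
Conditions: SmI2 (2.2 equiv), THF–MeOH, −90 °C
Reagents that add atoms: none
Why: In the SmI2 reduction of an α,β-epoxy carbonyl compound the ketyl cleaves the Cα–O bond (C9–O) while C8–O keeps its configuration, and the samarium enolate should be protonated at C9 from the α face because the two flanking axial methyls (C17, C20) cover the β face, giving 9α-H and an equatorial CHO.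

**Step 11**
Reactants: 14 1α,8α-dihydroxydriman-11-al
Product: 15 13,14,15,16-tetranorlabd-11-ene-1α,8α-diol
Conditions: Ph3PCH3Br, KOtBu, THF, 0 °C → rt (excess ylide)
Reagents that add atoms: methyltriphenylphosphonium bromide, C[P+](c1ccccc1)(c1ccccc1)c1ccccc1.[Br-]
Why: In this Wittig methylenation the unstabilised ylide is too weak a base to deprotonate the tertiary carbinol to any extent, which should hold back retro-aldol cleavage and C9 epimerisation.

**Step 12**
Reactants: 15 13,14,15,16-tetranorlabd-11-ene-1α,8α-diol
Product: 16 1-O-(phenoxythiocarbonyl) derivative of 15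
Conditions: PhOC(S)Cl, pyridine, DMAP, CH2Cl2, rt
Reagents that add atoms: O-phenyl chlorothionoformate, S=C(Cl)Oc1ccccc1
Why: Thioacylation (first half of the Barton–McCombie sequence) should take the secondary 1α-OH, since the tertiary 8α-OH is too hindered to be acylated.

**Step 13**
Reactants: 16 1-O-(phenoxythiocarbonyl) derivative of 15
Product: 17 13,14,15,16-tetranorlabd-11-en-8α-ol
Conditions: Bu3SnH, AIBN (cat.), PhMe (0.1 M), 100 °C
Reagents that add atoms: none
Why: In this Barton–McCombie deoxygenation the stannyl radical adds to C=S, the C1–O bond fragments, and the secondary C1 radical should be reduced by the stannane faster than it can attack the vinyl group in a 4-exo or 5-endo mode, which removes the last helper.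

**Step 14**
Reactants: 18 but-2-yn-1-ol
Product: 20 (E)-3-iodobut-2-en-1-ol, via C,O-dizirconated butenol 19 (not isolated)
Conditions: Cp2Zr(H)Cl (2.2 equiv), THF, rt; then I2, 0 °C
Reagents that add atoms: zirconocene chloride hydride, [H][Zr](Cl)(C1C=CC=C1)C1C=CC=C1 (Zr in 19 only); iodine, II
Why: In this hydrozirconation–iodination Zr–H adds syn, the excess reagent should equilibrate zirconium to the less hindered methyl-bearing carbon, and iododemetalation proceeds with retention, so iodine ends trans to CH2OH.

**Step 15**
Reactants: 17 13,14,15,16-tetranorlabd-11-en-8α-ol; 20 (E)-3-iodobut-2-en-1-ol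
Product: 22 labd-13(E)-ene-8α,15-diol, via B-alkyl-9-BBN 21 (not isolated)
Conditions: 9-BBN, THF, rt; then 20, Pd(dppf)Cl2 (cat.), AsPh3, Cs2CO3, DMF–H2O, rt
Reagents that add atoms: 9-borabicyclo[3.3.1]nonane, B1C2CCCC1CCC2 (B in 21 only)
Why: In this B-alkyl Suzuki–Miyaura coupling 9-BBN adds anti-Markovnikov to the monosubstituted alkene (boron on C12) and the sp3–sp2 coupling keeps the geometry of the iodide, which forms C12–C13 and sets 13E.

**Step 16**
Reactants: 22 labd-13(E)-ene-8α,15-diol
Product: 23 8α-hydroxylabd-13(E)-en-15-yl acetate (target)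
Conditions: Ac2O, pyridine, CH2Cl2, 0 °C
Reagents that add atoms: acetic anhydride, CC(=O)OC(C)=O
Why: Selective O-acetylation should take only the primary allylic alcohol, because the tertiary 8α-OH does not react without forcing conditions.

**Compound list**
1 | 3-ethoxy-2-methylcyclohex-2-en-1-one | CCOC1=C(C)C(=O)CCC1 | starting material
2 | 3-ethoxy-2,6-dimethylcyclohex-2-en-1-one (racemic, not isolated) | CCOC1=C(C)C(=O)C(C)CC1 | intermediate
3 | 3-ethoxy-2,6,6-trimethylcyclohex-2-en-1-one | CCOC1=C(C)C(=O)C(C)(C)CC1 | intermediate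
4 | 3-ethoxy-2,6,6-trimethyl-1-vinylcyclohex-2-en-1-ol (racemic, not isolated) | CCOC1=C(C)C(O)(C=C)C(C)(C)CC1 | intermediate
5 | 2,4,4-trimethyl-3-vinylcyclohex-2-en-1-one | C=CC1=C(C)C(=O)CCC1(C)C | intermediate
6 | (S)-2,4,4-trimethyl-3-vinylcyclohex-2-en-1-ol | O[C@H]1CCC(C)(C)C(C=C)=C1C | intermediate
7 | but-2-ynoic acid | CC#CC(=O)O | starting material
8 | (S)-2,4,4-trimethyl-3-vinylcyclohex-2-en-1-yl but-2-ynoate | CC#CC(=O)O[C@H]1CCC(C)(C)C(C=C)=C1C | intermediate
9 | drima-5,8-dien-11,1α-olide (10β-CH3) | O=C1O[C@H]2CCC(C)(C)C3=CCC(C)=C1[C@@]23C | intermediate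
10 | 5α-drim-8-en-11,1α-olide | O=C1O[C@H]2CCC(C)(C)[C@@H]3CCC(C)=C1[C@@]23C | intermediate
11 | drim-8-ene-1α,11-diol | OCC1=C(C)CC[C@H]2C(C)(C)CC[C@H](O)[C@]12C | intermediate
12 | 8α,9α-epoxydrimane-1α,11-diol | OC[C@@]12O[C@]1(C)CC[C@H]1C(C)(C)CC[C@H](O)[C@]21C | intermediate
13 | 8α,9α-epoxy-1α-hydroxydriman-11-al | O=C[C@@]12O[C@]1(C)CC[C@H]1C(C)(C)CC[C@H](O)[C@]21C | intermediate
14 | 1α,8α-dihydroxydriman-11-al (9α-H) | O=C[C@@H]1[C@@]2(C)[C@@H](O)CCC(C)(C)[C@@H]2CC[C@@]1(C)O | intermediate
15 | 13,14,15,16-tetranorlabd-11-ene-1α,8α-diol | C=C[C@@H]1[C@@]2(C)[C@@H](O)CCC(C)(C)[C@@H]2CC[C@@]1(C)O | intermediate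
16 | 1-O-(phenoxythiocarbonyl) derivative of 15 | C=C[C@@H]1[C@@]2(C)[C@@H](OC(=S)Oc3ccccc3)CCC(C)(C)[C@@H]2CC[C@@]1(C)O | intermediate
17 | 13,14,15,16-tetranorlabd-11-en-8α-ol | C=C[C@@H]1[C@@]2(C)CCCC(C)(C)[C@@H]2CC[C@@]1(C)O | intermediate
18 | but-2-yn-1-ol | CC#CCO | starting material
19 | (E)-C3,O-bis(chlorozirconocenyl)but-2-en-1-ol (not isolated) | C/C(=C\CO[Zr](Cl)(C1C=CC=C1)C1C=CC=C1)[Zr](Cl)(C1C=CC=C1)C1C=CC=C1 | intermediate
20 | (E)-3-iodobut-2-en-1-ol | C/C(I)=C\CO | intermediate
21 | 12-(9-borabicyclo[3.3.1]nonan-9-yl)-13,14,15,16-tetranorlabdan-8α-ol (not isolated) | B1(CC[C@@H]2[C@@]3(C)CCCC(C)(C)[C@@H]3CC[C@@]2(C)O)C2CCCC1CCC2 | intermediate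
22 | labd-13(E)-ene-8α,15-diol | OC/C=C(\C)CC[C@@H]1[C@@]2(C)CCCC(C)(C)[C@@H]2CC[C@@]1(C)O | intermediate
23 | 8α-hydroxylabd-13(E)-en-15-yl acetate | CC(=O)OC/C=C(\C)CC[C@@H]1[C@@]2(C)CCCC(C)(C)[C@@H]2CC[C@@]1(C)O | target

Total step count: 16. Longest linear sequence: 15 (steps 1–13, 15, 16).

**Steps most likely to fail**

**Step 5.** The cycloaddition may be too slow at temperatures the dienylic ester tolerates, so that elimination, ionisation or a 1,5-hydrogen shift of the diene take over.
- The fallback sets out from 6 and uses a much more electron-poor alkyne.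
- Compound 6 is esterified (DCC, CH2Cl2, 0 °C) with 3-(4-methylphenylsulfonyl)prop-2-ynoic acid to the sulfonylpropynoate ester F1.
- F1 should cyclise at room temperature to the 8-sulfonyl dienyl lactone F2.
- Conjugate addition–elimination with Me2CuLi (Et2O, −78 → 0 °C) then exchanges the sulfonyl group for the C17 methyl group.
- The fallback comes back to the route at 9.

**Step 6.** Hydrogen uptake may fail or facial selectivity may be poor, because the lactone bridge holds ring A out of its chair and makes the trans-fused product strained.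
- The fallback sets out from 9 and changes both the order and the mechanism.
- LiAlH4 first opens the lactone to drima-5,8-diene-1α,11-diol F3.
- A radical hydrogen-atom-transfer hydrogenation (Mn(dpm)3 cat., PhSiH3, t-BuOOH, i-PrOH, rt) then reduces C5=C6 through the tertiary C5 radical, which should pick up hydrogen axially to give the trans-decalin.
- The tetrasubstituted C8=C9 should react more slowly.
- The fallback comes back to the route at 11.

**Step 10.** The aldehyde may be over-reduced by SmI2, or the aldol-type product may lose water.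

**Further compounds**
F1 | step 5 | (S)-2,4,4-trimethyl-3-vinylcyclohex-2-en-1-yl 3-(4-methylphenylsulfonyl)prop-2-ynoate | Cc1ccc(cc1)S(=O)(=O)C#CC(=O)O[C@H]1CCC(C)(C)C(C=C)=C1C
F2 | step 5 | 8-(4-methylphenylsulfonyl)-17-nor analogue of lactone 9 | O=C1O[C@H]2CCC(C)(C)C3=CCC(S(=O)(=O)c4ccc(C)cc4)=C1[C@@]23C
F3 | step 6 | drima-5,8-diene-1α,11-diol | OCC1=C(C)CC=C2C(C)(C)CC[C@H](O)[C@]12C
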